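Ring B, the 1,2,4-trisubstituted phenol ring (C1 carries the CH2), is built from a 2-pyrone and an alkyne. Its phenol oxygen on C3 and the tertiary carbinol oxygen on the carbon attached to C4 sit on neighbouring positions, so one diisopropylsilicon atom can hold both. The precursor is the mixed silaketal of 5-[2,3-bis(benzyloxy)-5-methylbenzyl]-3-hydroxy-2-pyrone and (S)-3,7-dimethyloct-1-yn-3-ol. On heating, the tethered alkyne should add across pyrone C3 and C6 and the adduct should lose CO2, forming the C3–C4 and C5–C6 bonds of ring B and placing the benzyl group para to the carbinol in one operation. The stereocentre is set earlier by asymmetric epoxidation and only carried through.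

Key step: step 14

Remark: ring A is the catechol ring, ring B the phenol ring. The carbinol carbon is S in 20–26 because its CIP order (O > sp or sp2 carbon > CH2 > CH3) never changes.
Remark: the C3 oxygen of the pyrone is installed before the C5 benzyl group, because palladium attacks C3 of 3,5-dibromo-2-pyrone first. The alkynol is made by asymmetric synthesis, since tertiary alcohols resolve poorly.
Assumption: geraniol of high E purity is used, since the Z isomer would give the opposite configuration at C3.

Step 1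
Reactants: 1 2-methoxy-4-methylphenol (creosol)
Product: 3 2-hydroxy-3-methoxy-5-methylbenzaldehyde, via hydroxymethyl phenol 2 (not isolated)
Conditions: MgCl2, Et3N, (CH2O)n, MeCN, reflux
Reagents that add atoms: formaldehyde (as paraformaldehyde), C=O
Why: Magnesium-mediated ortho-formylation of a phenol (Casiraghi-type): the magnesium phenoxide is hydroxymethylated at C6, the only free ortho position (para carries the methyl group), and a second formaldehyde oxidises the benzylic alkoxide by hydride transfer.

Step 2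
Reactants: 3 2-hydroxy-3-methoxy-5-methylbenzaldehyde
Product: 4 2,3-dihydroxy-5-methylbenzaldehyde
Conditions: BBr3, CH2Cl2, −78 → 0 °C; H2O
Reagents that add atoms: none
Why: Lewis acid cleavage of an aryl methyl ether with BBr3, which is fast for a methoxy group next to a chelating phenol and is run cold enough for the aldehyde to survive.

Step 3
Reactants: 4 2,3-dihydroxy-5-methylbenzaldehyde
Product: 5 2,3-bis(benzyloxy)-5-methylbenzaldehyde
Conditions: BnBr, K2CO3, DMF, 60 °C
Reagents that add atoms: benzyl bromide, BrCc1ccccc1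
Why: Williamson ether synthesis on both phenols; benzyl ethers are chosen because they tolerate organozinc reagents, silyl triflates, heat and fluoride and leave under neutral hydrogenolysis.

Step 4
Reactants: 5 2,3-bis(benzyloxy)-5-methylbenzaldehyde
Product: 6 [2,3-bis(benzyloxy)-5-methylphenyl]methanol
Conditions: NaBH4, MeOH–THF, 0 °C
Reagents that add atoms: none
Why: Borohydride reduction of an aryl aldehyde; the benzyl ethers are inert.

Step 5
Reactants: 6 [2,3-bis(benzyloxy)-5-methylphenyl]methanol
Product: 7 1,2-bis(benzyloxy)-3-(chloromethyl)-5-methylbenzene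
Conditions: SOCl2, CH2Cl2, 0 → 23 °C
Reagents that add atoms: thionyl chloride, O=S(Cl)Cl
Why: Chlorodehydroxylation of an electron-rich benzylic alcohol through its chlorosulfite; the chloride is preferred to the bromide because it gives less Wurtz coupling in the later zinc insertion.

Step 6
Reactants: 8 coumalic acid
Product: 10 3,5-dibromo-2H-pyran-2-one, via 3-bromocoumalic acid 9 (not isolated)
Conditions: NBS (2.5 equiv), LiOAc, MeCN–H2O, 23 °C
Reagents that add atoms: N-bromosuccinimide, O=C1CCC(=O)N1Br
Why: Electrophilic bromination at C3 followed by Hunsdiecker-type ipso-bromodecarboxylation of the C5 carboxylate (halodecarboxylation of an unsaturated acid with NBS and acetate).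

Step 7
Reactants: 10 3,5-dibromo-2H-pyran-2-one
Product: 12 5-bromo-3-hydroxy-2H-pyran-2-one, via 3-boryl pyrone 11 (not isolated)
Conditions: B2pin2 (1.05 equiv), PdCl2(dppf), KOAc, 1,4-dioxane, 80 °C; then 30% H2O2, pH 7 buffer, THF, 0 °C
Reagents that add atoms: hydrogen peroxide, OO (oxygen of the 3-OH); bis(pinacolato)diboron, CC1(C)OB(OC1(C)C)B1OC(C)(C)C(C)(C)O1 (boron of 11 only)
Why: Miyaura borylation then boronate oxidation: zerovalent palladium inserts first into the C3–Br bond next to the lactone carbonyl, the innately more reactive site of this dibromide without copper, and the weak base KOAc spares the pyrone ring and disfavours Suzuki self-coupling.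

Step 8
Reactants: 7 1,2-bis(benzyloxy)-3-(chloromethyl)-5-methylbenzene; 12 5-bromo-3-hydroxy-2H-pyran-2-one
Product: 14 5-[2,3-bis(benzyloxy)-5-methylbenzyl]-3-hydroxy-2H-pyran-2-one, via benzylzinc chloride 13 (not isolated)
Conditions: 7, Zn dust, LiCl, THF, 25 °C; then 12, Pd(OAc)2 (2 mol%), SPhos (4 mol%), THF, 25 °C, slow addition of 13 (1.5 equiv); citric acid work-up
Reagents that add atoms: none
Why: Negishi sp3–sp2 cross-coupling after LiCl-assisted zinc insertion into the benzylic chloride; Pd/SPhos couplings of benzylic zinc halides are known to outrun protonolysis by phenol-type OH groups on slow addition, and only one C–Br bond is left so no site selectivity is needed.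

Step 9
Reactants: 15 geraniol
Product: 16 [(2S,3S)-3-methyl-3-(4-methylpent-3-en-1-yl)oxiran-2-yl]methanol
Conditions: Ti(OiPr)4 (5 mol%), L-(+)-DET (7.5 mol%), t-BuOOH, 4 Å MS, CH2Cl2, −20 °C
Reagents that add atoms: tert-butyl hydroperoxide, CC(C)(C)OO
Why: Katsuki–Sharpless asymmetric epoxidation: the titanium L-(+)-tartrate catalyst delivers oxygen to one face of the allylic 2,3-alkene, setting C3 (the future carbinol carbon) and C2 both as S; the E geometry fixes their relative configuration and the 6,7-alkene, which has no directing hydroxyl, is untouched.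

Step 10
Reactants: 16 [(2S,3S)-3-methyl-3-(4-methylpent-3-en-1-yl)oxiran-2-yl]methanol
Product: 17 [(2S,3S)-3-methyl-3-(4-methylpentyl)oxiran-2-yl]methanol
Conditions: H2 (1 atm), Pt/C, EtOAc, 23 °C
Reagents that add atoms: none
Why: Heterogeneous catalytic hydrogenation of the isolated trisubstituted alkene; an epoxide that is neither benzylic nor allylic is inert under neutral conditions and no stereocentre is touched.

Step 11
Reactants: 17 [(2S,3S)-3-methyl-3-(4-methylpentyl)oxiran-2-yl]methanol
Product: 18 (2R,3S)-2-(chloromethyl)-3-methyl-3-(4-methylpentyl)oxirane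
Conditions: PPh3, CCl4, NaHCO3, reflux
Reagents that add atoms: carbon tetrachloride, ClC(Cl)(Cl)Cl
Why: Appel reaction on the primary alcohol; the epoxide survives the buffered neutral conditions, and the change of the C2 descriptor from S to R reflects only the new CIP ranking of CH2Cl.

Step 12
Reactants: 18 (2R,3S)-2-(chloromethyl)-3-methyl-3-(4-methylpentyl)oxirane
Product: 20 (S)-3,7-dimethyloct-1-yn-3-ol, via chlorovinyl alkoxide 19 (not isolated)
Conditions: n-BuLi (3.3 equiv), THF, −40 → −20 °C; NH4Cl aq
Reagents that add atoms: none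
Why: Base-induced fragmentation of a 2,3-epoxy chloride to a propargylic alcohol (double elimination): lithiation next to chlorine opens the epoxide, a second equivalent eliminates HCl and a third holds the acetylide; the C3–O bond is never broken, so the S configuration from step 9 is retained.

Step 13
Reactants: 20 (S)-3,7-dimethyloct-1-yn-3-ol; 14 5-[2,3-bis(benzyloxy)-5-methylbenzyl]-3-hydroxy-2H-pyran-2-one
Product: 22 5-[2,3-bis(benzyloxy)-5-methylbenzyl]-3-[({[(3S)-3,7-dimethyloct-1-yn-3-yl]oxy}di(propan-2-yl)silyl)oxy]-2H-pyran-2-one, via silyl triflate 21 (not isolated)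
Conditions: 20, iPr2Si(OTf)2 (1.0 equiv), 2,6-lutidine (3 equiv), CH2Cl2, −78 → 0 °C; then 14, 0 → 23 °C
Reagents that add atoms: di(propan-2-yl)silanediyl bis(trifluoromethanesulfonate), CC(C)[Si](OS(=O)(=O)C(F)(F)F)(OS(=O)(=O)C(F)(F)F)C(C)C
Why: Stepwise formation of an unsymmetrical silaketal (temporary silicon tether) from a silyl bis-triflate: the hindered tertiary alcohol displaces only one triflate and the acidic pyrone enol then takes the second; the carbinol C–O bond is not involved.

Step 14
Reactants: 22 5-[2,3-bis(benzyloxy)-5-methylbenzyl]-3-[({[(3S)-3,7-dimethyloct-1-yn-3-yl]oxy}di(propan-2-yl)silyl)oxy]-2H-pyran-2-one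
Product: 24 (4S)-7-[2,3-bis(benzyloxy)-5-methylbenzyl]-4-methyl-4-(4-methylpentyl)-2,2-di(propan-2-yl)-4H-1,3,2-benzodioxasiline, via bridged bicyclic lactone 23 (not isolated)
Conditions: PhMe (0.01 M), BHT (10 mol%), sealed tube, 160 °C
Reagents that add atoms: none
Why: The 3-silyloxy-2-pyrone acts as the diene through C3 and C6 and the tethered terminal alkyne as the dienophile in an intramolecular [4+2] cycloaddition to the 2-oxabicyclo[2.2.2]octadienone 23, which at this temperature loses CO2 by retro-[4+2] cycloreversion to give the arene. The closest known reaction types are the intramolecular 2-pyrone–alkyne Diels–Alder/decarboxylation route to benzenes and Diels–Alder reactions of partners joined by a temporary silicon tether. Ring B is closed by the cycloaddition itself (its C3–C4 and C5–C6 bonds) and aromatised by the cycloreversion, while the six-membered dioxasiline closes in the same event as the tether ring of a type 1 intramolecular Diels–Alder reaction, through the C3–C4 bond. No stereocentre is created in 24: the bridgehead centres of 23 vanish with CO2, and the quaternary carbinol, with no α-hydrogen and no bond broken, cannot epimerise. Only regioselectivity is needed, and the four-atom O–Si–O–C tether secures it because only the carbinol-bearing alkyne carbon can reach pyrone C3, so the benzyl group ends para to the carbinol; the two isopropyl groups and the quaternary carbinol favour the folded conformation, and the benzyl ethers are inert.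

Step 15
Reactants: 24 (4S)-7-[2,3-bis(benzyloxy)-5-methylbenzyl]-4-methyl-4-(4-methylpentyl)-2,2-di(propan-2-yl)-4H-1,3,2-benzodioxasiline
Product: 25 5-[2,3-bis(benzyloxy)-5-methylbenzyl]-2-[(2S)-2-hydroxy-6-methylheptan-2-yl]phenol
Conditions: TBAF·3H2O, THF, 0 → 23 °C
Reagents that add atoms: none
Why: Fluoride-induced cleavage of both Si–O bonds of the silylene; the basic medium avoids ionisation of the tertiary benzylic alcohol and the benzyl ethers are inert.

Step 16
Reactants: 25 5-[2,3-bis(benzyloxy)-5-methylbenzyl]-2-[(2S)-2-hydroxy-6-methylheptan-2-yl]phenol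
Product: 26 asperchondol A
Conditions: H2 (1 atm), Pd/C, EtOAc, 23 °C
Reagents that add atoms: none
Why: Hydrogenolysis of the two aryl benzyl ethers; under neutral, acid-free conditions the hindered tertiary benzylic C–OH bond should not be cleaved and the stereocentre is unaffected.

Compound list
1 | 2-methoxy-4-methylphenol (creosol) | COc1cc(C)ccc1O | starting material
2 | 2-(hydroxymethyl)-6-methoxy-4-methylphenol (formed as its magnesium phenoxide) | COc1cc(C)cc(CO)c1O | intermediate
3 | 2-hydroxy-3-methoxy-5-methylbenzaldehyde | COc1cc(C)cc(C=O)c1O | intermediate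
4 | 2,3-dihydroxy-5-methylbenzaldehyde | Cc1cc(O)c(O)c(C=O)c1 | intermediate
5 | 2,3-bis(benzyloxy)-5-methylbenzaldehyde | Cc1cc(OCc2ccccc2)c(OCc2ccccc2)c(C=O)c1 | intermediate
6 | [2,3-bis(benzyloxy)-5-methylphenyl]methanol | Cc1cc(OCc2ccccc2)c(OCc2ccccc2)c(CO)c1 | intermediate
7 | 1,2-bis(benzyloxy)-3-(chloromethyl)-5-methylbenzene | Cc1cc(OCc2ccccc2)c(OCc2ccccc2)c(CCl)c1 | intermediate
8 | coumalic acid (2-oxo-2H-pyran-5-carboxylic acid) | O=C(O)C1=COC(=O)C=C1 | starting material
9 | 3-bromocoumalic acid (3-bromo-2-oxo-2H-pyran-5-carboxylic acid) | O=C(O)C1=COC(=O)C(Br)=C1 | intermediate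
10 | 3,5-dibromo-2H-pyran-2-one | O=C1OC=C(Br)C=C1Br | intermediate
11 | 5-bromo-3-(4,4,5,5-tetramethyl-1,3,2-dioxaborolan-2-yl)-2H-pyran-2-one | CC1(C)OB(OC1(C)C)C1=CC(Br)=COC1=O | intermediate
12 | 5-bromo-3-hydroxy-2H-pyran-2-one | O=C1OC=C(Br)C=C1O | intermediate
13 | [2,3-bis(benzyloxy)-5-methylbenzyl]zinc chloride | Cc1cc(OCc2ccccc2)c(OCc2ccccc2)c(C[Zn]Cl)c1 | intermediate
14 | 5-[2,3-bis(benzyloxy)-5-methylbenzyl]-3-hydroxy-2H-pyran-2-one | Cc1cc(OCc2ccccc2)c(OCc2ccccc2)c(CC2=COC(=O)C(O)=C2)c1 | intermediate
15 | geraniol, (E)-3,7-dimethylocta-2,6-dien-1-ol | CC(C)=CCC/C(C)=C/CO | starting material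
16 | [(2S,3S)-3-methyl-3-(4-methylpent-3-en-1-yl)oxiran-2-yl]methanol | OC[C@@H]1O[C@@]1(C)CCC=C(C)C | intermediate
17 | [(2S,3S)-3-methyl-3-(4-methylpentyl)oxiran-2-yl]methanol | OC[C@@H]1O[C@@]1(C)CCCC(C)C | intermediate
18 | (2R,3S)-2-(chloromethyl)-3-methyl-3-(4-methylpentyl)oxirane | ClC[C@@H]1O[C@@]1(C)CCCC(C)C | intermediate
19 | lithium (3S)-1-chloro-3,7-dimethyloct-1-en-3-olate (alkene geometry not defined) | [Li+].[O-][C@@](C=CCl)(C)CCCC(C)C | intermediate
20 | (S)-3,7-dimethyloct-1-yn-3-ol | C#C[C@@](C)(O)CCCC(C)C | intermediate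
21 | {[(3S)-3,7-dimethyloct-1-yn-3-yl]oxy}di(propan-2-yl)silyl trifluoromethanesulfonate | CC(C)[Si](C(C)C)(OS(=O)(=O)C(F)(F)F)O[C@](C)(C#C)CCCC(C)C | intermediate
22 | 5-[2,3-bis(benzyloxy)-5-methylbenzyl]-3-[({[(3S)-3,7-dimethyloct-1-yn-3-yl]oxy}di(propan-2-yl)silyl)oxy]-2H-pyran-2-one | Cc1cc(OCc2ccccc2)c(OCc2ccccc2)c(CC2=COC(=O)C(O[Si](C(C)C)(C(C)C)O[C@](C)(C#C)CCCC(C)C)=C2)c1 | intermediate
23 | 2-oxabicyclo[2.2.2]octa-5,7-dien-3-one cycloadduct of 22, fused to the dioxasiline (carbinol S; both bridgehead diastereomers, bridgeheads not specified) | Cc1cc(OCc2ccccc2)c(OCc2ccccc2)c(CC2=CC34O[Si](C(C)C)(C(C)C)O[C@@](C)(CCCC(C)C)C3=CC2OC4=O)c1 | intermediate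
24 | (4S)-7-[2,3-bis(benzyloxy)-5-methylbenzyl]-4-methyl-4-(4-methylpentyl)-2,2-di(propan-2-yl)-4H-1,3,2-benzodioxasiline | Cc1cc(OCc2ccccc2)c(OCc2ccccc2)c(Cc2ccc3c(c2)O[Si](C(C)C)(C(C)C)O[C@@]3(C)CCCC(C)C)c1 | intermediate
25 | 5-[2,3-bis(benzyloxy)-5-methylbenzyl]-2-[(2S)-2-hydroxy-6-methylheptan-2-yl]phenol | Cc1cc(OCc2ccccc2)c(OCc2ccccc2)c(Cc2ccc([C@@](C)(O)CCCC(C)C)c(O)c2)c1 | intermediate
26 | asperchondol A, 3-{3-hydroxy-4-[(2S)-2-hydroxy-6-methylheptan-2-yl]benzyl}-5-methylbenzene-1,2-diol | Cc1cc(O)c(O)c(Cc2ccc([C@@](C)(O)CCCC(C)C)c(O)c2)c1 | target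

Total step count: 16.
Longest linear sequence: 10 steps (steps 1–5, 8, 13, 14, 15, 16); the pyrone branch (steps 6, 7) and the alkynol branch (steps 9–12) converge at steps 8 and 13.

Steps most likely to fail

Step 14. The pyronyl O–Si bond may be cleaved by traces of water or by heat before the cycloaddition occurs, or the unactivated alkyne may react so slowly that the pyrone decomposes at the temperature required. The fallback sets out from 7 and comes back at 25; ring B is then taken from a purchased arene and no cycloaddition is used. The zinc reagent 13 made from 7 is coupled under the conditions of step 8 with commercial 1-(4-bromo-2-hydroxyphenyl)ethan-1-one to give 1-{4-[2,3-bis(benzyloxy)-5-methylbenzyl]-2-hydroxyphenyl}ethan-1-one F1. Addition of (4-methylpentyl)magnesium bromide (3 equiv, THF, 0 °C) gives racemic 5-[2,3-bis(benzyloxy)-5-methylbenzyl]-2-(2-hydroxy-6-methylheptan-2-yl)phenol F2. Preparative chromatography on a chiral stationary phase separates F2 into 25 and 5-[2,3-bis(benzyloxy)-5-methylbenzyl]-2-[(2R)-2-hydroxy-6-methylheptan-2-yl]phenol F3; 25 then enters step 16.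

Step 7. Oxidative addition may compete at C5, or the bromo boronate may undergo Suzuki-type self-coupling as it forms. The fallback sets out from 7 and 10, comes back at 14 and replaces steps 7 and 8; the carbon substituent goes on first and boron is introduced on a monobromide. Chloride 7 is treated with Bu3SnLi (THF, −78 °C) to give tributyl[2,3-bis(benzyloxy)-5-methylbenzyl]stannane F4. Stille coupling of F4 with 10 under copper-assisted conditions that reverse the site preference of this dibromide (Pd(PPh3)4, CuI 1 equiv, DMF, 50 °C) should give 5-[2,3-bis(benzyloxy)-5-methylbenzyl]-3-bromo-2H-pyran-2-one F5. Miyaura borylation of its only C–Br bond gives 5-[2,3-bis(benzyloxy)-5-methylbenzyl]-3-(4,4,5,5-tetramethyl-1,3,2-dioxaborolan-2-yl)-2H-pyran-2-one F6, which buffered H2O2 oxidises to 14.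

Step 8. The acidic enol may protonate the benzylzinc reagent, or the chelating hydroxypyronate may bind zinc and palladium so that the C–Br bond stays unreacted. The fallback sets out from 12 and comes back at 14; the enol is masked. Silylation of 12 (TBSCl, imidazole, CH2Cl2) gives 5-bromo-3-[(tert-butyldimethylsilyl)oxy]-2H-pyran-2-one F7. Negishi coupling of F7 with 13 under the conditions of step 8 gives 5-[2,3-bis(benzyloxy)-5-methylbenzyl]-3-[(tert-butyldimethylsilyl)oxy]-2H-pyran-2-one F8, and HF·pyridine in THF then frees 14.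

Further compounds
F1 | step 14 | 1-{4-[2,3-bis(benzyloxy)-5-methylbenzyl]-2-hydroxyphenyl}ethan-1-one | CC(=O)c1ccc(Cc2cc(C)cc(OCc3ccccc3)c2OCc2ccccc2)cc1O
F2 | step 14 | racemic 5-[2,3-bis(benzyloxy)-5-methylbenzyl]-2-(2-hydroxy-6-methylheptan-2-yl)phenol | CC(O)(CCCC(C)C)c1ccc(Cc2cc(C)cc(OCc3ccccc3)c2OCc2ccccc2)cc1O
F3 | step 14 | 5-[2,3-bis(benzyloxy)-5-methylbenzyl]-2-[(2R)-2-hydroxy-6-methylheptan-2-yl]phenol | Cc1cc(OCc2ccccc2)c(OCc2ccccc2)c(Cc2ccc([C@](C)(O)CCCC(C)C)c(O)c2)c1
F4 | step 7 | tributyl[2,3-bis(benzyloxy)-5-methylbenzyl]stannane | CCCC[Sn](CCCC)(CCCC)Cc1cc(C)cc(OCc2ccccc2)c1OCc1ccccc1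
F5 | step 7 | 5-[2,3-bis(benzyloxy)-5-methylbenzyl]-3-bromo-2H-pyran-2-one | Cc1cc(OCc2ccccc2)c(OCc2ccccc2)c(CC2=COC(=O)C(Br)=C2)c1
F6 | step 7 | 5-[2,3-bis(benzyloxy)-5-methylbenzyl]-3-(4,4,5,5-tetramethyl-1,3,2-dioxaborolan-2-yl)-2H-pyran-2-one | Cc1cc(OCc2ccccc2)c(OCc2ccccc2)c(CC2=COC(=O)C(B3OC(C)(C)C(C)(C)O3)=C2)c1
F7 | step 8 | 5-bromo-3-[(tert-butyldimethylsilyl)oxy]-2H-pyran-2-one | CC(C)(C)[Si](C)(C)OC1=CC(Br)=COC1=O
F8 | step 8 | 5-[2,3-bis(benzyloxy)-5-methylbenzyl]-3-[(tert-butyldimethylsilyl)oxy]-2H-pyran-2-one | Cc1cc(OCc2ccccc2)c(OCc2ccccc2)c(CC2=COC(=O)C(O[Si](C)(C)C(C)(C)C)=C2)c1
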